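## Retrosynthetic overview

1. The C2' methylene comes from a C2' ketone (Peterson olefination, with silyl ether cleavage in the same acid step); the trans C3–Cl/C4–Br pair comes from the C3=C4 ring alkene of an α-hydroxy ketone by hydroxyl-directed bromochlorination.
2. The C2' ketone comes from a ring aldehyde and the Grignard reagent of the C3'–C7' unit, which is made from (R)-α-hydroxy-γ-butyrolactone (source of the C5' stereocenter).
3. The only ring, the cyclohexane, is closed in one [4+2] event: C1–C2 from 2-(4-methoxybenzoyloxy)acrolein, C3–C6 from (E)-1-trimethylsilyl-2-methylbuta-1,3-diene, forming bonds C1–C6 and C2–C3; C1 (S) is set by a chiral diammonium catalyst.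
4. Enabling feature: ring carbon C1 bears an oxygen and a carbonyl-level carbon (C2') and lies 1,4 to the methyl-bearing C4, while C3/C4 carry trans vicinal halogens (a masked C3=C4 alkene). C1–C2 is therefore a captodative acrolein unit and C3–C4–C5–C6 a 2-methylbutadiene; silicon on the terminus that becomes C3 shifts the cycloadduct alkene from C4=C5 to C3=C4.
5. Order: dienophile (steps 1–2), diene (3–4), ring (5–6), side chain (7–10), union and end game (11–15).

Key step: step 5

Assumption 1: the (R)-diammonium salt is taken to leave open the face of the iminium ion that leads to the (1S)-adduct; the sense of induction should be checked on the first run and the (S)-diamine used if it is reversed.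

Assumption 2: "target numbering" means ring C1 (carbinol), C3 (CHCl), C4 (CBrMe) and side chain C1'–C7' (C2' on the ring, C5' the carbinol); compound names use their own locants. The two epimers of 7 at the silyl-bearing carbon are carried on together.

## Route

Step 1
Reactants: 1 2,2-dimethyl-1,3-dioxan-5-one
Product: 2 2,2-dimethyl-4H-1,3-dioxin-5-yl 4-methoxybenzoate
Conditions: 4-MeOC6H4COCl, Et3N, DMAP (cat.), CH2Cl2, 0 °C to rt
Reagents that add atoms: 4-methoxybenzoyl chloride, COc1ccc(cc1)C(Cl)=O
Why: The α,α'-dioxygenated ketone enolises readily and should be O-acylated by the acylammonium species to the enol ester (enol ester formation).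

Step 2
Reactants: 2 2,2-dimethyl-4H-1,3-dioxin-5-yl 4-methoxybenzoate
Product: 3 3-oxoprop-1-en-2-yl 4-methoxybenzoate (2-(4-methoxybenzoyloxy)acrolein)
Conditions: toluene, 110 °C, used directly
Reagents that add atoms: none
Why: Retro-hetero-Diels–Alder cleavage of the 4H-1,3-dioxin is driven by loss of acetone and unmasks the 2-acyloxyacrolein.

Step 3
Reactants: 4 3-methyl-2,5-dihydrothiophene 1,1-dioxide
Product: 5 3-methyl-2-(trimethylsilyl)-2,5-dihydrothiophene 1,1-dioxide (racemic)
Conditions: LiN(SiMe3)2 added to 4 and Me3SiCl, THF, −78 °C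
Reagents that add atoms: chlorotrimethylsilane, C[Si](C)(C)Cl
Why: The amide base should remove the proton α to sulfur at C2, where the allyl anion places charge on C2 and C4 and not on the methyl-bearing C3, and the chlorosilane in the flask traps the anion before ring opening (α-silylation of a 3-sulfolene).

Step 4
Reactants: 5 3-methyl-2-(trimethylsilyl)-2,5-dihydrothiophene 1,1-dioxide
Product: 6 (E)-trimethyl(2-methylbuta-1,3-dien-1-yl)silane
Conditions: toluene, 110–120 °C, N2 sweep, distillation
Reagents that add atoms: none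
Why: Cheletropic extrusion of SO2 is suprafacial and disrotatory with the silyl group turning outward, so the (E)-1-silyl diene should result.

Step 5
Reactants: 3 3-oxoprop-1-en-2-yl 4-methoxybenzoate; 6 (E)-trimethyl(2-methylbuta-1,3-dien-1-yl)silane
Product: 7 (1S,5RS)-1-formyl-4-methyl-5-(trimethylsilyl)cyclohex-3-en-1-yl 4-methoxybenzoate
Conditions: (R)-1,1'-binaphthyl-2,2'-diamine (10 mol%), Tf2NH (19 mol%), EtCN, −78 to −40 °C, 6 in excess
Reagents that add atoms: none
Why: The primary ammonium salt condenses with aldehyde 3 to an α-acyloxy iminium ion, whose lowered LUMO undergoes a concerted but asynchronous [4+2] cycloaddition with s-cis diene 6, and hydrolysis releases 7 and the catalyst. The closest known reaction type is the primary-ammonium (iminium) catalysed enantioselective Diels–Alder reaction of α-acyloxyacroleins with dienes. The single carbocycle is closed by intermolecular [4+2] cycloaddition, suprafacial on both partners, which forms the C1–C6 and C2–C3 bonds (target numbering) at once. The quaternary C1 stereocenter (S) is set by the catalyst, whose binaphthyl backbone and second ammonium group (hydrogen-bonded to the acyloxy carbonyl) leave one face of the iminium alkene open, while the silyl-bearing carbon forms as an endo/exo mixture that does not matter because it becomes sp2 in step 6. The step needs regiocontrol (dienophile CH2 to the silylated diene terminus, fully substituted carbon to the free CH2 terminus), and the substrate secures it three ways: the 2-methyl group (para rule) and the C–Si bond (β-silicon hyperconjugation) both stabilise the positive charge that builds on the methyl-bearing diene carbon when the dienophile β-carbon attacks the silylated terminus, and the congested dienophile carbon bonds to the unhindered terminus. Low temperature and the absence of free acid (all Tf2NH is bound as ammonium) should protect the vinylsilane and the allylsilane product from early protodesilylation.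

Step 6
Reactants: 7 (1S,5RS)-1-formyl-4-methyl-5-(trimethylsilyl)cyclohex-3-en-1-yl 4-methoxybenzoate
Product: 8 (1S)-1-formyl-4-methylcyclohex-3-en-1-yl 4-methoxybenzoate
Conditions: CF3CO2H (1.5 equiv), CH2Cl2, −20 to 0 °C, NaHCO3 quench on consumption of 7
Reagents that add atoms: none
Why: SE2' protodesilylation of the allylsilane: the proton adds to the alkene CH γ to silicon and the β-silyl cation loses the silyl group, so both epimers of 7 should give the alkene between the methyl-bearing carbon and the former silyl carbon (C3=C4 of the target); exposure is kept short because acid-induced double-bond migration would amount to racemisation at C1.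

Step 7
Reactants: 9 (R)-3-hydroxydihydrofuran-2(3H)-one
Product: 10 (R)-3-[(tert-butyldimethylsilyl)oxy]dihydrofuran-2(3H)-one
Conditions: t-BuMe2SiCl, imidazole, DMF, rt
Reagents that add atoms: tert-butyl(chloro)dimethylsilane, CC(C)(C)[Si](C)(C)Cl
Why: Silyl ether formation on the secondary alcohol; the stereocenter is not touched.

Step 8
Reactants: 10 (R)-3-[(tert-butyldimethylsilyl)oxy]dihydrofuran-2(3H)-one
Product: 11 (R)-3-[(tert-butyldimethylsilyl)oxy]-5-hydroxypentan-2-one (in equilibrium with its cyclic hemiketal)
Conditions: MeLi (1.05 equiv), THF, −78 °C, NH4Cl quench at −78 °C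
Reagents that add atoms: methyllithium, [Li]C
Why: Mono-addition of MeLi to the γ-lactone; the lithium hemiketalate should be stable at −78 °C, which prevents a second addition.

Step 9
Reactants: 11 (R)-3-[(tert-butyldimethylsilyl)oxy]-5-hydroxypentan-2-one
Product: 12 (R)-3-[(tert-butyldimethylsilyl)oxy]-4-methylpent-4-en-1-ol
Conditions: Ph3PCH3Br, n-BuLi (2.5 equiv of ylide), THF, 0 °C
Reagents that add atoms: methyltriphenylphosphonium bromide, C[P+](c1ccccc1)(c1ccccc1)c1ccccc1.[Br-]
Why: Wittig methylenation of the ketone form of the lactol; the lithium counter-ion and 0 °C are chosen to hold back 1,3-silyl migration to the primary alkoxide and enolisation at the silyloxy-bearing stereocenter.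

Step 10
Reactants: 12 (R)-3-[(tert-butyldimethylsilyl)oxy]-4-methylpent-4-en-1-ol
Product: 13 (R)-[(5-bromo-2-methylpent-1-en-3-yl)oxy](tert-butyl)dimethylsilane
Conditions: CBr4, PPh3, 2,6-lutidine, CH2Cl2, 0 °C
Reagents that add atoms: carbon tetrabromide, BrC(Br)(Br)Br
Why: Appel bromination (SN2 at the primary carbinol carbon under near-neutral conditions) should leave the allylic silyl ether and the alkene alone.

Step 11
Reactants: 13 (R)-[(5-bromo-2-methylpent-1-en-3-yl)oxy](tert-butyl)dimethylsilane; 8 (1S)-1-formyl-4-methylcyclohex-3-en-1-yl 4-methoxybenzoate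
Product: 16 (1S)-1-[(1RS,4R)-4-[(tert-butyldimethylsilyl)oxy]-1-hydroxy-5-methylhex-5-en-1-yl]-4-methylcyclohex-3-en-1-ol, via Grignard reagent 14 (not isolated), via magnesium alkoxide of hydroxy ester 15 (not isolated)
Conditions: Mg, THF, rt; then 8, −78 °C; then MeMgBr (3.5 equiv), −78 to 0 °C; NH4Cl
Reagents that add atoms: none
Why: The primary Grignard reagent should add to the aldehyde (no α-hydrogen, so no enolisation) at −78 °C faster than to the hindered tertiary aryl ester, and excess MeMgBr then cleaves the 4-methoxybenzoate, directly or after 1,2-acyl shift to the new alkoxide; the new carbinol stereocenter is left uncontrolled because step 12 removes it.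

Step 12
Reactants: 16 (1S)-1-[(1RS,4R)-4-[(tert-butyldimethylsilyl)oxy]-1-hydroxy-5-methylhex-5-en-1-yl]-4-methylcyclohex-3-en-1-ol
Product: 17 (4R)-4-[(tert-butyldimethylsilyl)oxy]-1-[(1S)-1-hydroxy-4-methylcyclohex-3-en-1-yl]-5-methylhex-5-en-1-one
Conditions: 2-iodoxybenzoic acid, DMSO, rt
Reagents that add atoms: none
Why: 2-Iodoxybenzoic acid oxidises the secondary hydroxyl of a 1,2-diol to the ketone without glycol cleavage and cannot oxidise the tertiary one.

Step 13
Reactants: 17 (4R)-4-[(tert-butyldimethylsilyl)oxy]-1-[(1S)-1-hydroxy-4-methylcyclohex-3-en-1-yl]-5-methylhex-5-en-1-one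
Product: 18 (4R)-1-[(1S,3S,4S)-4-bromo-3-chloro-1-hydroxy-4-methylcyclohexyl]-4-[(tert-butyldimethylsilyl)oxy]-5-methylhex-5-en-1-one
Conditions: ClTi(OiPr)3 (1.2 equiv), then NBS (1.1 equiv), hexanes/CH2Cl2, −20 °C
Reagents that add atoms: N-bromosuccinimide, O=C1CCC(=O)N1Br; chlorotitanium triisopropoxide, CC(C)O[Ti](Cl)(OC(C)C)OC(C)C
Why: Proposed new method: the C1 alkoxide exchanges onto tetravalent titanium (held also by the ketone oxygen), NBS forms the bromonium ion reversibly on either face of the C3=C4 alkene, and only the ion on the face opposite to the axial C1–O bond can be opened by chloride transfer from titanium to C3 through a six-membered, trans-diaxial transition state in the chair that keeps the acyl group equatorial. This should place chlorine on C3 cis to the C1 oxygen (S) and leave bromine on the tertiary C4 on the other face (S, anti addition), while the undirected side-chain alkene reacts more slowly. The closest known reaction type is the titanium-alkoxide-directed bromochlorination of allylic alcohols with NBS and ClTi(OiPr)3, in which chloride goes to the alkene carbon nearer the hydroxyl against the Markovnikov preference; here it is extended from an allylic to a tertiary homoallylic ring alcohol.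

Step 14
Reactants: 18 (4R)-1-[(1S,3S,4S)-4-bromo-3-chloro-1-hydroxy-4-methylcyclohexyl]-4-[(tert-butyldimethylsilyl)oxy]-5-methylhex-5-en-1-one
Product: 19 (2RS,5R)-2-[(1S,3S,4S)-4-bromo-3-chloro-1-hydroxy-4-methylcyclohexyl]-5-[(tert-butyldimethylsilyl)oxy]-6-methyl-1-(trimethylsilyl)hept-6-en-2-ol
Conditions: Me3SiCH2Li (3 equiv), CeCl3 (3 equiv, dried), THF, −78 °C; NH4Cl
Reagents that add atoms: (trimethylsilyl)methyllithium, [Li]C[Si](C)(C)C
Why: Addition stage of a Peterson olefination: the organocerium reagent is nucleophilic but barely basic, so it should add to the hindered α-alkoxy ketone without E2 loss of HBr or HCl and without enolisation; the new carbinol stereocenter is irrelevant.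

Step 15
Reactants: 19 (2RS,5R)-2-[(1S,3S,4S)-4-bromo-3-chloro-1-hydroxy-4-methylcyclohexyl]-5-[(tert-butyldimethylsilyl)oxy]-6-methyl-1-(trimethylsilyl)hept-6-en-2-ol
Product: 20 (1S,3S,4S)-4-bromo-3-chloro-1-[(5R)-5-hydroxy-6-methylhepta-1,6-dien-2-yl]-4-methylcyclohexan-1-ol
Conditions: aq. HF (48%), MeCN, 0 °C to rt
Reagents that add atoms: none
Why: Acid-promoted Peterson elimination (ionisation of the hydroxyl β to silicon and loss of Me3SiF) should form the exocyclic methylene while the same HF cleaves the silyl ether; the tertiary bromide, deactivated towards ionisation by the neighbouring chlorine, should survive the weakly acidic medium.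

## Compound list

1 | 2,2-dimethyl-1,3-dioxan-5-one | CC1(C)OCC(=O)CO1 | starting material
2 | 2,2-dimethyl-4H-1,3-dioxin-5-yl 4-methoxybenzoate | CC1(C)OCC(OC(=O)c2ccc(OC)cc2)=CO1 | intermediate
3 | 3-oxoprop-1-en-2-yl 4-methoxybenzoate | C=C(OC(=O)c1ccc(OC)cc1)C=O | intermediate
4 | 3-methyl-2,5-dihydrothiophene 1,1-dioxide | CC1=CCS(=O)(=O)C1 | starting material
5 | 3-methyl-2-(trimethylsilyl)-2,5-dihydrothiophene 1,1-dioxide (racemic) | CC1=CCS(=O)(=O)C1[Si](C)(C)C | intermediate
6 | (E)-trimethyl(2-methylbuta-1,3-dien-1-yl)silane | C=C/C(C)=C/[Si](C)(C)C | intermediate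
7 | (1S,5RS)-1-formyl-4-methyl-5-(trimethylsilyl)cyclohex-3-en-1-yl 4-methoxybenzoate (both epimers at the silyl carbon) | O=C[C@]1(OC(=O)c2ccc(OC)cc2)CC=C(C)C([Si](C)(C)C)C1 | intermediate
8 | (1S)-1-formyl-4-methylcyclohex-3-en-1-yl 4-methoxybenzoate | O=C[C@]1(OC(=O)c2ccc(OC)cc2)CCC(C)=CC1 | intermediate
9 | (R)-3-hydroxydihydrofuran-2(3H)-one | O=C1OCC[C@H]1O | starting material
10 | (R)-3-[(tert-butyldimethylsilyl)oxy]dihydrofuran-2(3H)-one | O=C1OCC[C@H]1O[Si](C)(C)C(C)(C)C | intermediate
11 | (R)-3-[(tert-butyldimethylsilyl)oxy]-5-hydroxypentan-2-one | CC(=O)[C@H](O[Si](C)(C)C(C)(C)C)CCO | intermediate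
12 | (R)-3-[(tert-butyldimethylsilyl)oxy]-4-methylpent-4-en-1-ol | C=C(C)[C@H](O[Si](C)(C)C(C)(C)C)CCO | intermediate
13 | (R)-[(5-bromo-2-methylpent-1-en-3-yl)oxy](tert-butyl)dimethylsilane | C=C(C)[C@H](O[Si](C)(C)C(C)(C)C)CCBr | intermediate
14 | {(3R)-3-[(tert-butyldimethylsilyl)oxy]-4-methylpent-4-en-1-yl}magnesium bromide | C=C(C)[C@H](O[Si](C)(C)C(C)(C)C)CC[Mg]Br | intermediate
15 | (1S)-1-[(1RS,4R)-4-[(tert-butyldimethylsilyl)oxy]-1-hydroxy-5-methylhex-5-en-1-yl]-4-methylcyclohex-3-en-1-yl 4-methoxybenzoate (present as its bromomagnesium alkoxide) | C=C(C)[C@H](O[Si](C)(C)C(C)(C)C)CCC(O)[C@]1(OC(=O)c2ccc(OC)cc2)CCC(C)=CC1 | intermediate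
16 | (1S)-1-[(1RS,4R)-4-[(tert-butyldimethylsilyl)oxy]-1-hydroxy-5-methylhex-5-en-1-yl]-4-methylcyclohex-3-en-1-ol | C=C(C)[C@H](O[Si](C)(C)C(C)(C)C)CCC(O)[C@]1(O)CCC(C)=CC1 | intermediate
17 | (4R)-4-[(tert-butyldimethylsilyl)oxy]-1-[(1S)-1-hydroxy-4-methylcyclohex-3-en-1-yl]-5-methylhex-5-en-1-one | C=C(C)[C@H](O[Si](C)(C)C(C)(C)C)CCC(=O)[C@]1(O)CCC(C)=CC1 | intermediate
18 | (4R)-1-[(1S,3S,4S)-4-bromo-3-chloro-1-hydroxy-4-methylcyclohexyl]-4-[(tert-butyldimethylsilyl)oxy]-5-methylhex-5-en-1-one | C=C(C)[C@H](O[Si](C)(C)C(C)(C)C)CCC(=O)[C@]1(O)CC[C@](C)(Br)[C@@H](Cl)C1 | intermediate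
19 | (2RS,5R)-2-[(1S,3S,4S)-4-bromo-3-chloro-1-hydroxy-4-methylcyclohexyl]-5-[(tert-butyldimethylsilyl)oxy]-6-methyl-1-(trimethylsilyl)hept-6-en-2-ol | C=C(C)[C@H](O[Si](C)(C)C(C)(C)C)CCC(O)(C[Si](C)(C)C)[C@]1(O)CC[C@](C)(Br)[C@@H](Cl)C1 | intermediate
20 | (1S,3S,4S)-4-bromo-3-chloro-1-[(5R)-5-hydroxy-6-methylhepta-1,6-dien-2-yl]-4-methylcyclohexan-1-ol | C=C(C)[C@H](O)CCC(=C)[C@]1(O)CC[C@](C)(Br)[C@@H](Cl)C1 | target

## Step count and risks

Total step count: 15. Longest linear sequence: 9 steps (for example 1, 2, 5, 6, 11, 12, 13, 14, 15).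

**Step 13 (proposed new method).** What may go wrong: chloride transfer from the titanium alkoxide may be too slow, so that external chloride attack at the tertiary C4, transannular ether formation by the C1 oxygen, or bromination of the side-chain alkene take over. The fallback uses known chemistry, sets out from 17 and returns at 18. Chlorohydroxylation of the ring alkene with trichloroisocyanuric acid in aqueous acetone at 0 °C (chloronium ion opened by water at the tertiary carbon in a trans-diaxial manner, in the chair that keeps the acyl group equatorial) should give (4R)-4-[(tert-butyldimethylsilyl)oxy]-1-[(1S,3S,4S)-3-chloro-1,4-dihydroxy-4-methylcyclohexyl]-5-methylhex-5-en-1-one F1. The C4 tertiary hydroxyl is then exchanged for bromide under neutral conditions with 1-bromo-N,N,2-trimethylprop-1-en-1-amine in CH2Cl2 at 0 °C; ionisation is assisted by the neighbouring chlorine, so bromide should enter anti to it and give 18. The C1 hydroxyl, next to the ketone, cannot ionise and should be returned on bicarbonate work-up, although partial O-acylation there is possible.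

**Step 5 (key step).** What may go wrong: the cycloaddition may be too slow or lose regio- or facial control with the acid-sensitive silyl diene, or the ammonium salt may protodesilylate the diene. The fallback replaces catalyst control by a covalently bound auxiliary; it sets out from 6 and returns at 17. (S)-Lactic acid and pivalaldehyde are condensed under acid catalysis to (2S,5S)-2-tert-butyl-5-methyl-1,3-dioxolan-4-one F2. Radical bromination with NBS gives (2R)-5-bromo-2-tert-butyl-5-methyl-1,3-dioxolan-4-one F3 (same arrangement at the acetal carbon, the descriptor changes with the bromine). Dehydrobromination with Et3N gives (2S)-2-tert-butyl-5-methylene-1,3-dioxolan-4-one F4. Thermal cycloaddition of F4 with 6 (toluene, 90 °C), with the diene approaching anti to the tert-butyl group and the same regiochemical control as in step 5, should give (2S,5S,9RS)-2-tert-butyl-8-methyl-9-(trimethylsilyl)-1,3-dioxaspiro[4.5]dec-7-en-4-one F5. Protodesilylation as in step 6 gives (2S,5S)-2-tert-butyl-8-methyl-1,3-dioxaspiro[4.5]dec-7-en-4-one F6. Aminolysis with MeNH(OMe)·HCl and i-PrMgCl releases pivalaldehyde and gives (1S)-1-hydroxy-N-methoxy-N,4-dimethylcyclohex-3-ene-1-carboxamide F7. Addition of Grignard reagent 14 (excess) to F7 gives 17 directly.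

**Step 14.** What may go wrong: the organometallic may act as a base or attack the tertiary bromide (loss of HBr), or addition to the hindered carbonyl next to the metal alkoxide may be incomplete. The fallback sets out from 18 and returns at 20. Direct carbonyl methylenation with Cp2TiMe2 (excess, toluene, 65 °C, a titanium methylidene and no carbanion) should give (1S,3S,4S)-4-bromo-1-[(5R)-5-[(tert-butyldimethylsilyl)oxy]-6-methylhepta-1,6-dien-2-yl]-3-chloro-4-methylcyclohexan-1-ol F8, and HF·pyridine in THF then removes the silyl ether to give 20.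

## Further compounds

F1 | step 13 | (4R)-4-[(tert-butyldimethylsilyl)oxy]-1-[(1S,3S,4S)-3-chloro-1,4-dihydroxy-4-methylcyclohexyl]-5-methylhex-5-en-1-one | C=C(C)[C@H](O[Si](C)(C)C(C)(C)C)CCC(=O)[C@]1(O)CC[C@](C)(O)[C@@H](Cl)C1
F2 | step 5 | (2S,5S)-2-tert-butyl-5-methyl-1,3-dioxolan-4-one | C[C@@H]1O[C@H](C(C)(C)C)OC1=O
F3 | step 5 | (2R)-5-bromo-2-tert-butyl-5-methyl-1,3-dioxolan-4-one | CC1(Br)O[C@H](C(C)(C)C)OC1=O
F4 | step 5 | (2S)-2-tert-butyl-5-methylene-1,3-dioxolan-4-one | C=C1O[C@H](C(C)(C)C)OC1=O
F5 | step 5 | (2S,5S,9RS)-2-tert-butyl-8-methyl-9-(trimethylsilyl)-1,3-dioxaspiro[4.5]dec-7-en-4-one | CC(C)(C)[C@@H]1OC(=O)[C@@]2(CC=C(C)C([Si](C)(C)C)C2)O1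
F6 | step 5 | (2S,5S)-2-tert-butyl-8-methyl-1,3-dioxaspiro[4.5]dec-7-en-4-one | CC(C)(C)[C@@H]1OC(=O)[C@@]2(CCC(C)=CC2)O1
F7 | step 5 | (1S)-1-hydroxy-N-methoxy-N,4-dimethylcyclohex-3-ene-1-carboxamide | CON(C)C(=O)[C@]1(O)CCC(C)=CC1
F8 | step 14 | (1S,3S,4S)-4-bromo-1-[(5R)-5-[(tert-butyldimethylsilyl)oxy]-6-methylhepta-1,6-dien-2-yl]-3-chloro-4-methylcyclohexan-1-ol | C=C(C)[C@H](O[Si](C)(C)C(C)(C)C)CCC(=C)[C@]1(O)CC[C@](C)(Br)[C@@H](Cl)C1
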